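**Retrosynthetic overview**
1. The target is a 2,3-cis-3,4-trans flavan-3-ol (upper unit) bonded through its C4 to C6 of all-cis teracacidin (lower unit); after the key step only methanolysis and debenzylation remain.
2. Key disconnection: upper ring C is opened at C4–C4a and at C2–C3, giving diaryl acetal 6 (source of the aryl oxocarbenium ion C4a=C8a–O1(+)=C2) and the E enol benzoate 19 (C3=C4) on C6 of the protected lower unit; the forward reaction is a catalytic asymmetric formal [4+2] (oxa-Povarov).
3. Enabling feature: in upper ring C, O1–C2 is an aryl benzyl ether whose ring A carbon C4a is ortho to O1 and para to the C7 oxygen; C4 is benzylic to lower ring A at C6, which is para to the lower O1 and ortho to the lower O7, so a C4 cation is strongly stabilised and is captured by C4a.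
4. Lower unit: the pyranone ring of daphnetin becomes lower ring C (chromene acetal, asymmetric C2 arylation, bromohydrin, CO2 closure with inversion to the all-cis 3,4-carbonate); C6 is then iodinated and converted by boryl-Heck reaction and copper-catalysed acyloxylation into 19.
5. Ring order: all benzene rings are bought; lower ring C is inherited from the coumarin and refunctionalised (steps 4–7); upper ring C is formed last (step 12).

Key step: step 12

Remark: CIP descriptors are given in flavan numbering and can differ between protected intermediates and the target for the same spatial arrangement (priority changes only), so the SMILES strings are authoritative; the antipode of each chiral catalyst is to be chosen to give the stated configuration.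

**Step 1**
Reactants: 1 2,3-bis(benzyloxy)benzaldehyde
Product: 3 2,3-bis(benzyloxy)phenol, via aryl formate 2 (not isolated)
Conditions: mCPBA, CH2Cl2, 0 °C to rt; then K2CO3 (cat.), MeOH, rt
Reagents that add atoms: mCPBA, OOC(=O)c1cccc(Cl)c1
Why: Baeyer–Villiger (Dakin-type) oxidation, in which the electron-rich dialkoxyaryl group migrates to oxygen, should give the formate, which mild methanolysis cleaves to the phenol.

**Step 2**
Reactants: 4 3,4-bis(benzyloxy)benzaldehyde; 3 2,3-bis(benzyloxy)phenol (2.1 equiv)
Product: 6 3,4-bis(benzyloxy)benzaldehyde bis[2,3-bis(benzyloxy)phenyl] acetal, via benzal chloride 5 (not isolated)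
Conditions: SOCl2, DMF (cat.), CH2Cl2, 0 °C to rt, evaporate; then 3, NaH, THF/DMF, 0 °C to rt
Reagents that add atoms: none
Why: Deoxodichlorination of an electron-rich benzaldehyde followed by twofold Williamson-type substitution of the ionisable benzal chloride by the phenoxide should give the symmetrical diaryl acetal, either C–O bond of which later ionises to the same aryl oxocarbenium ion.

**Step 3**
Reactants: 7 daphnetin (7,8-dihydroxycoumarin)
Product: 8 7,8-bis(benzyloxy)coumarin
Conditions: BnBr, K2CO3, DMF, 60 °C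
Reagents that add atoms: benzyl bromide, BrCc1ccccc1
Why: Williamson etherification of both phenols.

**Step 4**
Reactants: 8 7,8-bis(benzyloxy)coumarin
Product: 10 7,8-bis(benzyloxy)-2-ethoxy-2H-chromene (racemic), via lactol 9 (not isolated)
Conditions: DIBAL-H, CH2Cl2, −78 °C, aqueous work-up; then EtOH, PPTS (cat.), rt
Reagents that add atoms: ethanol, CCO
Why: Partial hydride reduction of the lactone gives the lactol, which acid-catalysed acetalisation through the stabilised benzopyrylium ion should convert into the ethyl acetal.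

**Step 5**
Reactants: 10 7,8-bis(benzyloxy)-2-ethoxy-2H-chromene; 11 [4-(benzyloxy)phenyl]boronic acid
Product: 13 (S)-7,8-bis(benzyloxy)-2-[4-(benzyloxy)phenyl]-2H-chromene, via diethyl arylboronate 12 (not isolated)
Conditions: 11, EtOH, 4 Å MS, toluene; then 10, tartaric-acid-derived chiral hydroxy acid amide (5 mol %), Ce(OTf)4 (5 mol %), EtOAc, −20 °C, dark
Reagents that add atoms: none
Why: Enantioselective Petasis-type addition of an aryl boronate to the benzopyrylium ion released from a chromene acetal under chiral hydroxy acid/lanthanide triflate catalysis, a known reaction of 2-ethoxy-2H-chromenes; the chiral boronate complex sets C2 and the catalyst antipode is chosen for the S flavene.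

**Step 6**
Reactants: 13 (S)-flavene
Product: 14 (2R,3S,4R)-7,8-bis(benzyloxy)-2-[4-(benzyloxy)phenyl]-3-bromochroman-4-ol
Conditions: NBS (1.05 equiv), DMSO/H2O, 0 °C, dark
Reagents that add atoms: N-bromosuccinimide, BrN1C(=O)CCC1=O; water, O
Why: Bromohydrin formation, in which bromine should add to C3 on the face anti to the C2 aryl group and water should open at the O1/O7-stabilised benzylic C4 anti to bromine, giving Br trans and OH cis to the aryl group.

**Step 7**
Reactants: 14 trans bromohydrin
Product: 15 all-cis (2R,3S,4R)-7,8-bis(benzyloxy)-2-[4-(benzyloxy)phenyl]chromane-3,4-diyl carbonate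
Conditions: CO2 (1 atm), Cs2CO3, DMF, 25–40 °C
Reagents that add atoms: carbon dioxide, O=C=O
Why: Carboxylative cyclisation of a halohydrin, in which the C4 alkoxide captures CO2 and the carbonate anion displaces bromide at C3 with inversion (5-exo-tet), so both oxygens end up cis to the C2 aryl group.

**Step 8**
Reactants: 15 all-cis carbonate
Product: 16 6-iodo derivative of 15
Conditions: NIS, TFA (cat.), MeCN/CH2Cl2, 0 °C
Reagents that add atoms: N-iodosuccinimide, IN1C(=O)CCC1=O
Why: Electrophilic aromatic iodination should occur at C6, the only ring A position that is para to O1 and ortho to the C7 oxygen.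

**Step 9**
Reactants: 16 aryl iodide
Product: 17 6-[(E)-2-(4,4,5,5-tetramethyl-1,3,2-dioxaborolan-2-yl)vinyl] derivative of 15
Conditions: vinylboronic acid pinacol ester (2 equiv), Pd(P(t-Bu)3)2 (5 mol %), i-Pr2NH, toluene, 80 °C
Reagents that add atoms: vinylboronic acid pinacol ester, C=CB1OC(C)(C)C(C)(C)O1
Why: Heck–Mizoroki reaction of a vinylboronate under anhydrous amine-base conditions that suppress transmetalation; syn insertion and syn beta-hydride elimination should give the E alkenylboronate.

**Step 10**
Reactants: 17 alkenylboronate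
Product: 18 potassium (E)-alkenyltrifluoroborate
Conditions: KHF2 (aq.), MeOH, rt
Reagents that add atoms: potassium hydrogen difluoride, [K+].[F-].F
Why: Standard conversion of a pinacol boronate into the trifluoroborate salt, with the alkene geometry untouched.

**Step 11**
Reactants: 18 potassium alkenyltrifluoroborate
Product: 19 6-[(E)-2-(benzoyloxy)vinyl] derivative of 15
Conditions: PhCO2H, CuBr (10 mol %), DMAP (20 mol %), 4 Å MS, O2 (1 atm), MeCN, 60 °C
Reagents that add atoms: benzoic acid, OC(=O)c1ccccc1
Why: Copper-catalysed oxidative C–O coupling (Chan–Lam type) of an alkenyltrifluoroborate with a carboxylic acid, which is stereoretentive and should give the E enol ester.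

**Step 12**
Reactants: 6 diaryl acetal (1.3 equiv); 19 E enol benzoate
Product: 22 protected dimer (upper 3-O-benzoate; lower 3,4-carbonate; hepta-O-benzyl), via oxocarbenium ion 20 (not isolated), via dioxolanylium ion 21 (not isolated)
Conditions: chiral BINOL-derived imidodiphosphorimidate (IDPi) Brønsted acid (5 mol %), CH2Cl2/toluene, −60 to −30 °C
Reagents that add atoms: none
Why: Proposed new method: a catalytic asymmetric oxa-Povarov reaction in which the confined chiral acid ionises acetal 6 (loss of phenol 3) to the E aryl oxocarbenium ion 20 held as a contact ion pair, and 19 attacks C2 through its oxygen-bearing carbon C3 because the resulting C4 cation is benzylic to lower ring A (para to O1, ortho to O7) whereas the benzoyloxy group is a poor donor. The closest known reactions are the SnCl4-mediated oxa-Povarov reaction of aryl oxocarbenium ions with styrenes, the chiral phosphoric acid-catalysed Povarov reaction and imidodiphosphorimidate-catalysed additions of alkenes to oxocarbenium ions. Upper ring C is closed stepwise as a formal inverse-demand [4+2]: intermolecular C2–C3 bond formation, then six-membered Friedel–Crafts closure of C4a (ortho to O1, para to the C7 oxygen) onto C4. C2 is set by the chiral counteranion shielding one face of 20, C3 by an open antiperiplanar (Mukaiyama-type) approach that places the benzoate syn to O1 (2,3-cis), and C4 by the E geometry of 19 together with benzoate participation, since the trans-dioxolanylium ion 21 is opened by C4a with inversion (3,4-trans). The step needs regioselectivity (C3 and not C4 as the nucleophilic carbon), simple diastereoselectivity and enantiofacial control, which the electron-poor ester on an electron-rich styrene, the participating benzoate on an E alkene and the catalyst are meant to secure, while the single free position ortho to O1 in 6 makes the ring closure unambiguous. The cis-fused carbonate of 19 should survive because its benzylic C4–O bond is far less basic than the acetal and any ionisation is returned by the tethered carbonate.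

**Step 13**
Reactants: 22 protected dimer
Product: 23 hepta-O-benzyl triol (upper 3-OH; lower 3,4-diol)
Conditions: NaOMe (cat.), MeOH/THF, rt
Reagents that add atoms: none
Why: Zemplén-type transesterification should remove the benzoate and open the cyclic carbonate without touching the benzyl ethers or any stereocenter.

**Step 14**
Reactants: 23 hepta-O-benzyl triol
Product: 24 target
Conditions: H2 (1 atm), Pd(OH)2/C, THF/MeOH, rt, short contact time, filtration under argon
Reagents that add atoms: none
Why: Hydrogenolysis of the seven aryl benzyl ethers, which under neutral conditions should be much faster than cleavage of the benzylic C4–OH or of the pyran C–O bonds.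

**Compound list**
1 | 2,3-bis(benzyloxy)benzaldehyde | O=Cc1cccc(OCc2ccccc2)c1OCc1ccccc1 | starting material
2 | 2,3-bis(benzyloxy)phenyl formate | O=COc1cccc(OCc2ccccc2)c1OCc1ccccc1 | intermediate
3 | 2,3-bis(benzyloxy)phenol | Oc1cccc(OCc2ccccc2)c1OCc1ccccc1 | intermediate
4 | 3,4-bis(benzyloxy)benzaldehyde | O=Cc1ccc(OCc2ccccc2)c(OCc2ccccc2)c1 | starting material
5 | 1,2-bis(benzyloxy)-4-(dichloromethyl)benzene | ClC(Cl)c1ccc(OCc2ccccc2)c(OCc2ccccc2)c1 | intermediate
6 | 3,4-bis(benzyloxy)benzaldehyde bis[2,3-bis(benzyloxy)phenyl] acetal | C(Oc1cccc(OCc2ccccc2)c1OCc1ccccc1)(Oc1cccc(OCc2ccccc2)c1OCc1ccccc1)c1ccc(OCc2ccccc2)c(OCc2ccccc2)c1 | intermediate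
7 | daphnetin (7,8-dihydroxycoumarin) | O=c1ccc2ccc(O)c(O)c2o1 | starting material
8 | 7,8-bis(benzyloxy)coumarin | O=c1ccc2ccc(OCc3ccccc3)c(OCc3ccccc3)c2o1 | intermediate
9 | 7,8-bis(benzyloxy)-2H-chromen-2-ol (racemic lactol) | OC1C=Cc2ccc(OCc3ccccc3)c(OCc3ccccc3)c2O1 | intermediate
10 | 7,8-bis(benzyloxy)-2-ethoxy-2H-chromene (racemic) | CCOC1C=Cc2ccc(OCc3ccccc3)c(OCc3ccccc3)c2O1 | intermediate
11 | [4-(benzyloxy)phenyl]boronic acid | OB(O)c1ccc(OCc2ccccc2)cc1 | starting material
12 | diethyl [4-(benzyloxy)phenyl]boronate | CCOB(OCC)c1ccc(OCc2ccccc2)cc1 | intermediate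
13 | (S)-7,8-bis(benzyloxy)-2-[4-(benzyloxy)phenyl]-2H-chromene | C(c7ccccc7)Oc1ccc([C@H]2Oc3c(ccc(OCc7ccccc7)c3OCc7ccccc7)C=C2)cc1 | intermediate
14 | (2R,3S,4R)-7,8-bis(benzyloxy)-2-[4-(benzyloxy)phenyl]-3-bromochroman-4-ol (Br trans, OH cis to the 2-aryl group) | C(c7ccccc7)Oc1ccc([C@H]2Oc3c(ccc(OCc7ccccc7)c3OCc7ccccc7)[C@@H](O)[C@@H]2Br)cc1 | intermediate
15 | all-cis (2R,3S,4R)-7,8-bis(benzyloxy)-2-[4-(benzyloxy)phenyl]chromane-3,4-diyl carbonate (same spatial arrangement as the 2R,3R,4R diol) | C(c7ccccc7)Oc1ccc([C@H]2Oc3c(ccc(OCc7ccccc7)c3OCc7ccccc7)[C@H]4OC(=O)O[C@@H]24)cc1 | intermediate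
16 | 6-iodo derivative of 15 | C(c7ccccc7)Oc1ccc([C@H]2Oc3c(cc(I)c(OCc7ccccc7)c3OCc7ccccc7)[C@H]4OC(=O)O[C@@H]24)cc1 | intermediate
17 | 6-[(E)-2-(pinacolboryl)vinyl] derivative of 15 | C(c7ccccc7)Oc1ccc([C@H]2Oc3c(cc(/C=C/B5OC(C)(C)C(C)(C)O5)c(OCc7ccccc7)c3OCc7ccccc7)[C@H]4OC(=O)O[C@@H]24)cc1 | intermediate
18 | potassium (E)-alkenyltrifluoroborate derived from 17 | C(c7ccccc7)Oc1ccc([C@H]2Oc3c(cc(/C=C/[B-](F)(F)F)c(OCc7ccccc7)c3OCc7ccccc7)[C@H]4OC(=O)O[C@@H]24)cc1.[K+] | intermediate
19 | 6-[(E)-2-(benzoyloxy)vinyl] derivative of 15 | C(c7ccccc7)Oc1ccc([C@H]2Oc3c(cc(/C=C/OC(=O)c5ccccc5)c(OCc7ccccc7)c3OCc7ccccc7)[C@H]4OC(=O)O[C@@H]24)cc1 | intermediate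
20 | [2,3-bis(benzyloxy)phenyl][3,4-bis(benzyloxy)benzylidene]oxonium ion (aryl oxocarbenium ion, chiral counteranion) | C(=[O+]c1cccc(OCc2ccccc2)c1OCc1ccccc1)c1ccc(OCc2ccccc2)c(OCc2ccccc2)c1 | intermediate
21 | trans-4,5-disubstituted 2-phenyl-1,3-dioxolan-2-ylium ion (C2–C3 bond formed; C4 bridged by the benzoate; lower unit and C2 side chain trans) | C(c7ccccc7)Oc1ccc([C@H]2Oc3c(cc([C@@H]4[O+]=C(c5ccccc5)O[C@H]4[C@H](Oc4cccc(OCc7ccccc7)c4OCc7ccccc7)c4ccc(OCc7ccccc7)c(OCc7ccccc7)c4)c(OCc7ccccc7)c3OCc7ccccc7)[C@H]6OC(=O)O[C@@H]26)cc1 | intermediate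
22 | protected dimer: upper unit 2,3-cis-3,4-trans 3-O-benzoate (2R,3R,4R by CIP in this form); lower unit all-cis 3,4-carbonate (2R,3S,4R); seven benzyl ethers | C(c7ccccc7)Oc1ccc([C@H]2Oc3c(cc([C@H]4c5ccc(OCc7ccccc7)c(OCc7ccccc7)c5O[C@H](c5ccc(OCc7ccccc7)c(OCc7ccccc7)c5)[C@@H]4OC(=O)c5ccccc5)c(OCc7ccccc7)c3OCc7ccccc7)[C@H]6OC(=O)O[C@@H]26)cc1 | intermediate
23 | hepta-O-benzyl triol: upper unit 2,3-cis-3,4-trans 3-ol; lower unit all-cis (2R,3R,4R) 3,4-diol | C(c7ccccc7)Oc1ccc([C@H]2Oc3c(cc([C@H]4c5ccc(OCc7ccccc7)c(OCc7ccccc7)c5O[C@H](c5ccc(OCc7ccccc7)c(OCc7ccccc7)c5)[C@@H]4O)c(OCc7ccccc7)c3OCc7ccccc7)[C@@H](O)[C@H]2O)cc1 | intermediate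
24 | target: (2R,3R,4S)-3',4',7,8-tetrahydroxyflavan-3-ol joined C4 to C6 of (2R,3R,4R)-4',7,8-trihydroxyflavan-3,4-diol | Oc1ccc([C@H]2Oc3c(cc([C@H]4c5ccc(O)c(O)c5O[C@H](c5ccc(O)c(O)c5)[C@@H]4O)c(O)c3O)[C@@H](O)[C@H]2O)cc1 | target

**Totals and risks**
Total step count: 14. Longest linear sequence: 12 steps (7 to 24, steps 3–14).

Steps most likely to fail:

1. Step 12 (proposed new method). What may go wrong: the benzylic carbon rather than the benzoate-bearing carbon acting as nucleophile, poor simple diastereoselection (2,3-trans instead of 2,3-cis) or poor enantiofacial control, or competitive ionisation of the lower benzylic carbonate. The fallback uses known flavan-4-yl cation chemistry and forms the C4–C6 interflavan bond instead; it sets out from acetal 10 and carbonate 15 and returns at 22. Acetal 10 is arylated with commercial [3,4-bis(benzyloxy)phenyl]boronic acid under the step 5 protocol to (S)-7,8-bis(benzyloxy)-2-[3,4-bis(benzyloxy)phenyl]-2H-chromene F1. NBS in wet DMSO, as in step 6, gives the trans bromohydrin F2, and BzCl/pyridine gives its 4-O-benzoate F3. AgOTf with 2,6-di-tert-butylpyridine in CH2Cl2 at −40 °C, in the presence of 15, removes bromide with benzoate participation (Woodward–Prévost benzoxonium ion, cis to the aryl group). C6 of 15 then attacks C4 anti to the participating oxygen (Friedel–Crafts, 3,4-trans), which should give 22.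

2. Step 14. What may go wrong: hydrogenolysis of the activated benzylic C4–OH of the lower unit (over-reduction to the flavan-3-ol level) or incomplete debenzylation. The fallback sets out from 23 and returns at 24. MnO2 in CH2Cl2 oxidises only the benzylic C4–OH to the hepta-O-benzyl 4-ketone F4 (a 2,3-cis-dihydroflavonol unit). H2 with Pd(OH)2/C then removes the benzyl ethers to the free phenolic ketone F5, the aryl ketone being resistant. NaBH4 in EtOH at 0 °C reduces the ketone from the face anti to the 2-aryl and 3-hydroxy groups, the classical dihydroflavonol to flavan-3,4-diol reduction, which should give the 3,4-cis diol 24.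

3. Step 9. What may go wrong: competing Suzuki–Miyaura coupling at boron, protodeboronation, or oxidative addition of zerovalent palladium into the benzylic carbonate. The fallback is palladium-free, sets out from 15 and returns at 17. Vilsmeier–Haack formylation (POCl3, DMF) at C6 gives the 6-carbaldehyde F6. Takai–Utimoto olefination with (dichloromethyl)boronic acid pinacol ester, CrCl2 and LiI in THF should give the E alkenylboronate 17.

**Further compounds**
F1 | step 12 | (S)-7,8-bis(benzyloxy)-2-[3,4-bis(benzyloxy)phenyl]-2H-chromene | C(c7ccccc7)Oc1ccc([C@H]2Oc3c(ccc(OCc7ccccc7)c3OCc7ccccc7)C=C2)cc1OCc7ccccc7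
F2 | step 12 | (2R,3S,4R)-7,8-bis(benzyloxy)-2-[3,4-bis(benzyloxy)phenyl]-3-bromochroman-4-ol | C(c7ccccc7)Oc1ccc([C@H]2Oc3c(ccc(OCc7ccccc7)c3OCc7ccccc7)[C@@H](O)[C@@H]2Br)cc1OCc7ccccc7
F3 | step 12 | 4-O-benzoate of F2 (configuration unchanged) | C(c7ccccc7)Oc1ccc([C@H]2Oc3c(ccc(OCc7ccccc7)c3OCc7ccccc7)[C@@H](OC(=O)c5ccccc5)[C@@H]2Br)cc1OCc7ccccc7
F4 | step 14 | hepta-O-benzyl dimer with the lower C4 ketone (2,3-cis-dihydroflavonol unit) | C(c7ccccc7)Oc1ccc([C@H]2Oc3c(cc([C@H]4c5ccc(OCc7ccccc7)c(OCc7ccccc7)c5O[C@H](c5ccc(OCc7ccccc7)c(OCc7ccccc7)c5)[C@@H]4O)c(OCc7ccccc7)c3OCc7ccccc7)C(=O)[C@H]2O)cc1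
F5 | step 14 | free phenolic dimer with the lower C4 ketone | Oc1ccc([C@H]2Oc3c(cc([C@H]4c5ccc(O)c(O)c5O[C@H](c5ccc(O)c(O)c5)[C@@H]4O)c(O)c3O)C(=O)[C@H]2O)cc1
F6 | step 9 | 6-formyl derivative of 15 | C(c7ccccc7)Oc1ccc([C@H]2Oc3c(cc(C=O)c(OCc7ccccc7)c3OCc7ccccc7)[C@H]4OC(=O)O[C@@H]24)cc1
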